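**Plan**

1. Retrosynthesis: the C4 p-hydroxybenzoate is cut last. Then C7–C8 and C3a–C8a (azulene numbering of the target) are cut together, a retro-[5+2] that opens both carbocycles and leads to a 3-oxidopyrylium carrying a tethered 1,1-disubstituted alkene. The pyranone goes back to a 4-methyl-2-furyl carbinol, and this to a furyllithium, an α-hydroxy aldehyde and an epoxy alcohol.
2. Enabling feature: in the seven-membered ring the string C3a–C4(O)–C5–C6(CH3)–C7 carries its oxygen on the carbon next to the ring fusion, which is the pattern of C2–C6 of a 5-methyl-3-oxidopyrylium. C3–C2–C1 is a three-atom tether from C3a to the alkene carbon C8a, so the five- and the seven-membered ring can close in one event.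
3. Forward order: acyclic diol, furan, pyranone (temporary ring), then both carbocycles at once with a temporary 3a,7-oxygen bridge. Two samarium diiodide reductions excise the bridge oxygen: the first puts H on C3a, the second moves the alkene to C6=C7. Ketone reduction and esterification finish the route.
4. Stereochemistry: C3 from a Sharpless epoxidation (D-tartrate). C8a is set from C3 in the cycloaddition. C3a is set by protonation of a samarium enolate (trans fusion). C4 is set by hydride delivery from the C3 hydroxyl.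

Key step: step 8

Remark: C1 of 11 and 12 and C2/C6 of 13 and 14 are carried as stereoisomer mixtures, because these centres become planar in step 8. Azulene numbering of the target is used for all bicyclic compounds.

**Route**

Step 1
Reactants: 1 prop-2-yn-1-ol; 2 isopropylmagnesium chloride
Product: 3 3-methyl-2-methylidenebutan-1-ol
Conditions: 2 (2.5 equiv), CuI (10 mol %), Et2O, 0 °C to rt; aq. NH4Cl
Reagents that add atoms: none
Why: Copper-catalysed carbomagnesiation of the propargylic alkoxide, which holds magnesium at the terminal carbon, puts the isopropyl group on C2, and protonation on work-up should give the 2-substituted allylic alcohol; no stereocentre is formed.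

Step 2
Reactants: 3 3-methyl-2-methylidenebutan-1-ol
Product: 4 [(2R)-2-(propan-2-yl)oxiran-2-yl]methanol
Conditions: Ti(OiPr)4 (10 mol %), D-(−)-diisopropyl tartrate (12 mol %), t-BuOOH (2 equiv), 4 Å molecular sieves, CH2Cl2, −20 °C
Reagents that add atoms: tert-butyl hydroperoxide, CC(C)(C)OO
Why: Sharpless asymmetric epoxidation of a 2-substituted allylic alcohol, in which the D-tartrate catalyst should select the alkene face that gives the (R)-epoxide; this centre becomes C3 of the target and is the source of all absolute configuration.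

Step 3
Reactants: 4 [(2R)-2-(propan-2-yl)oxiran-2-yl]methanol; 5 (2-methylprop-2-en-1-yl)magnesium chloride
Product: 6 (2R)-5-methyl-2-(propan-2-yl)hex-5-ene-1,2-diol
Conditions: 5 (3 equiv), CuI (10 mol %), THF, −40 to 0 °C; aq. NH4Cl
Reagents that add atoms: none
Why: Copper-catalysed SN2 opening of the epoxide by the allylic Grignard reagent at the unsubstituted CH2 terminus, so no bond to the stereocentre is broken and its configuration is kept.

Step 4
Reactants: 6 (2R)-5-methyl-2-(propan-2-yl)hex-5-ene-1,2-diol
Product: 7 (2R)-2-hydroxy-5-methyl-2-(propan-2-yl)hex-5-enal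
Conditions: IBX (2-iodoxybenzoic acid, 1.5 equiv), EtOAc, 75 °C; used crude
Reagents that add atoms: none
Why: IBX oxidation of the primary alcohol, a reagent that oxidises 1,2-diols without glycol cleavage and leaves the tertiary hydroxyl alone; the α-carbon is quaternary and cannot epimerise.

Step 5
Reactants: 8 3-methylfuran
Product: 9 2-bromo-3-methylfuran
Conditions: NBS (1.0 equiv), DMF, 0 °C, dark; used as a solution
Reagents that add atoms: N-bromosuccinimide, O=C1CCC(=O)N1Br
Why: Electrophilic aromatic bromination at the furan α-position next to the methyl group, the most activated site; the bromine blocks C2 so that the later deprotonation can only take place at C5.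

Step 6
Reactants: 7 (2R)-2-hydroxy-5-methyl-2-(propan-2-yl)hex-5-enal; 9 2-bromo-3-methylfuran
Product: 12 (1RS,2R)-5-methyl-1-(4-methylfuran-2-yl)-2-(propan-2-yl)hex-5-ene-1,2-diol, via lithiofuran 10 (not isolated), via bromofuryl diol 11 (not isolated)
Conditions: 9 (2.5 equiv), LDA (2.4 equiv), THF, −78 °C; add 7, −78 °C; then n-BuLi (6 equiv), −78 °C; MeOH, −78 °C to rt
Reagents that add atoms: none
Why: Deprotonation of the only free α-CH of 9 gives 10, which adds 1,2 to the aldehyde (one equivalent is spent on the hydroxyl), and bromine–lithium exchange followed by protonation removes the blocking group in the same flask; the new carbinol centre forms as a mixture, which does not matter because it becomes sp2 in step 8.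

Step 7
Reactants: 12 (1RS,2R)-5-methyl-1-(4-methylfuran-2-yl)-2-(propan-2-yl)hex-5-ene-1,2-diol
Product: 13 (2RS,6RS)-6-hydroxy-2-[(3R)-3-hydroxy-2,6-dimethylhept-6-en-3-yl]-5-methyl-2H-pyran-3(6H)-one
Conditions: NBS (1.05 equiv), NaHCO3 (2 equiv), THF–H2O (4:1), 0 °C
Reagents that add atoms: water, O
Why: Achmatowicz rearrangement, in which bromonium-induced oxidative opening of the electron-rich furan (expected to be much faster than attack on the isolated alkene) is followed by closure of the secondary hydroxyl onto the enal to give the six-membered hemiacetal; the tertiary hydroxyl would need a seven-membered ring and should stay free.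

Step 8
Reactants: 13 (2RS,6RS)-6-hydroxy-2-[(3R)-3-hydroxy-2,6-dimethylhept-6-en-3-yl]-5-methyl-2H-pyran-3(6H)-one
Product: 16 (3R,3aS,7S,8aR)-3-hydroxy-6,8a-dimethyl-3-(propan-2-yl)-1,2,3,7,8,8a-hexahydro-4H-3a,7-epoxyazulen-4-one, via anomeric acetate 14 (not isolated), via oxidopyrylium ylide 15 (not isolated)
Conditions: Ac2O (1.3 equiv), Et3N (4 equiv), DMAP (5 mol %), MeCN, 0 °C; then 70 °C
Reagents that add atoms: none
Why: Acetylation of the hemiacetal and amine-induced loss of acetic acid from 14 generate the 5-methyl-3-oxidopyrylium 15, whose C2 and C6 termini (C3a and C7 of the target) add suprafacially across the tethered alkene C8a=C8 in a concerted thermal six-electron [5+2] cycloaddition. The closest known reaction type is the intramolecular oxidopyrylium–alkene cycloaddition of 6-acetoxy-2-(pent-4-enyl)pyranones. The cyclopentane closes by bonding the internal alkene carbon C8a to C3a over the three-atom tether, which can only span the ylide on the side of the oxygen bridge so that the C8a methyl points toward the enone bridge, and the seven-membered carbocycle closes at the same time by bonding C8 to C7, the ring oxygen remaining as a one-atom 3a,7-bridge. C8a is controlled by C3: the carbinol carbon sits next to the planar ylide with its hydroxyl in the ylide plane syn to the C4 oxido oxygen (hydrogen bond, least allylic 1,3-strain) and its isopropyl group on the face away from the alkene, so the alkene should add to the face that puts the C8a methyl cis to the C3 hydroxyl, and C3a and C7 are then fixed by the bridge, which lies anti to that methyl. The step needs the cycloaddition to outrun ylide dimerisation and retro-aldol loss of the side chain, which the five-membered tether and the fully substituted C3 (Thorpe–Ingold effect) should secure, while the regiochemistry is fixed by the tether length.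

Step 9
Reactants: 16 (3R,3aS,7S,8aR)-3-hydroxy-6,8a-dimethyl-3-(propan-2-yl)-1,2,3,7,8,8a-hexahydro-4H-3a,7-epoxyazulen-4-one
Product: 18 (3R,3aR,7S,8aR)-3,7-dihydroxy-6,8a-dimethyl-3-(propan-2-yl)-2,3,3a,7,8,8a-hexahydroazulen-4(1H)-one, via samarium enolate 17 (not isolated)
Conditions: SmI2 (2.5 equiv), MeOH (10 equiv), THF, −78 °C
Reagents that add atoms: none
Why: Two-electron reductive cleavage of the C–O bond α to the ketone by samarium diiodide gives enolate 17, and protonation at C3a is expected on the α-face that the oxygen has just left (the β-face carries the C8a methyl and the C3 oxygen), which also leads to the trans-fused ketone expected to be the more stable epimer because C4 is anti to the isopropyl group.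

Step 10
Reactants: 18 (3R,3aR,7S,8aR)-3,7-dihydroxy-6,8a-dimethyl-3-(propan-2-yl)-2,3,3a,7,8,8a-hexahydroazulen-4(1H)-one
Product: 19 (3R,3aR,7S,8aR)-3-hydroxy-6,8a-dimethyl-4-oxo-3-(propan-2-yl)-1,2,3,3a,4,7,8,8a-octahydroazulen-7-yl acetate
Conditions: Ac2O (2 equiv), pyridine, DMAP (5 mol %), CH2Cl2, 0 °C
Reagents that add atoms: acetic anhydride, CC(=O)OC(C)=O
Why: DMAP-catalysed acetylation of the secondary allylic alcohol, under which the hindered tertiary hydroxyl should not be acylated.

Step 11
Reactants: 19 (3R,3aR,7S,8aR)-3-hydroxy-6,8a-dimethyl-4-oxo-3-(propan-2-yl)-1,2,3,3a,4,7,8,8a-octahydroazulen-7-yl acetate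
Product: 21 (3R,3aR,8aR)-3-hydroxy-6,8a-dimethyl-3-(propan-2-yl)-2,3,3a,5,8,8a-hexahydroazulen-4(1H)-one, via samarium dienolate 20 (not isolated)
Conditions: SmI2 (2.5 equiv), t-BuOH (5 equiv), THF, −78 °C; aq. NH4Cl at −78 °C
Reagents that add atoms: none
Why: Samarium diiodide reduction of a γ-acyloxy enone expels acetate vinylogously to give dienolate 20, whose kinetic protonation at the α-carbon C5 should give the deconjugated C6=C7 alkene without touching the ring-fusion centre.

Step 12
Reactants: 21 (3R,3aR,8aR)-3-hydroxy-6,8a-dimethyl-3-(propan-2-yl)-2,3,3a,5,8,8a-hexahydroazulen-4(1H)-one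
Product: 22 jaeschkeanadiol, (3R,3aS,4S,8aR)-6,8a-dimethyl-3-(propan-2-yl)-1,2,3,3a,4,5,8,8a-octahydroazulene-3,4-diol
Conditions: Me4NBH(OAc)3 (5 equiv), MeCN–AcOH (1:1), −30 to 0 °C
Reagents that add atoms: none
Why: Evans–Saksena reduction, in which the β-oriented C3 hydroxyl binds boron and delivers hydride to the β-face of the C4 carbonyl, so the new hydroxyl should be α (1,3-anti to the C3 hydroxyl).

Step 13
Reactants: 22 jaeschkeanadiol; 23 4-(acetyloxy)benzoyl chloride
Product: 24 (3R,3aS,4S,8aR)-3-hydroxy-6,8a-dimethyl-3-(propan-2-yl)-1,2,3,3a,4,5,8,8a-octahydroazulen-4-yl 4-(acetyloxy)benzoate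
Conditions: 23 (1.5 equiv), pyridine, DMAP (0.2 equiv), CH2Cl2, 0 °C to rt
Reagents that add atoms: none
Why: DMAP-catalysed acylation with an acid chloride, in which only the secondary C4 hydroxyl should react because the tertiary C3 hydroxyl is too hindered; no stereocentre is touched.

Step 14
Reactants: 24 (3R,3aS,4S,8aR)-3-hydroxy-6,8a-dimethyl-3-(propan-2-yl)-1,2,3,3a,4,5,8,8a-octahydroazulen-4-yl 4-(acetyloxy)benzoate
Product: 25 ferutinine, (3R,3aS,4S,8aR)-3-hydroxy-6,8a-dimethyl-3-(propan-2-yl)-1,2,3,3a,4,5,8,8a-octahydroazulen-4-yl 4-hydroxybenzoate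
Conditions: pyrrolidine (2 equiv), CH2Cl2, 0 °C to rt
Reagents that add atoms: none
Why: Chemoselective aminolysis of the aryl acetate, which is far more electrophilic than the hindered secondary alkyl benzoate, should free the phenol and give the target.

**Compound list**

1 | prop-2-yn-1-ol | C#CCO | starting material
2 | isopropylmagnesium chloride | CC(C)[Mg]Cl | starting material
3 | 3-methyl-2-methylidenebutan-1-ol | CC(C)C(=C)CO | intermediate
4 | [(2R)-2-(propan-2-yl)oxiran-2-yl]methanol | OC[C@]1(C(C)C)CO1 | intermediate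
5 | (2-methylprop-2-en-1-yl)magnesium chloride | CC(=C)C[Mg]Cl | starting material
6 | (2R)-5-methyl-2-(propan-2-yl)hex-5-ene-1,2-diol | OC[C@](O)(C(C)C)CCC(C)=C | intermediate
7 | (2R)-2-hydroxy-5-methyl-2-(propan-2-yl)hex-5-enal | O=C[C@](O)(C(C)C)CCC(C)=C | intermediate
8 | 3-methylfuran | Cc1ccoc1 | starting material
9 | 2-bromo-3-methylfuran | Cc1ccoc1Br | intermediate
10 | (5-bromo-4-methylfuran-2-yl)lithium, formed in the flask | [Li]c1cc(C)c(Br)o1 | intermediate
11 | (1RS,2R)-1-(5-bromo-4-methylfuran-2-yl)-5-methyl-2-(propan-2-yl)hex-5-ene-1,2-diol, present in the flask as its dilithium alkoxide | Cc1cc(oc1Br)C(O)[C@](O)(C(C)C)CCC(C)=C | intermediate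
12 | (1RS,2R)-5-methyl-1-(4-methylfuran-2-yl)-2-(propan-2-yl)hex-5-ene-1,2-diol | Cc1coc(c1)C(O)[C@](O)(C(C)C)CCC(C)=C | intermediate
13 | (2RS,6RS)-6-hydroxy-2-[(3R)-3-hydroxy-2,6-dimethylhept-6-en-3-yl]-5-methyl-2H-pyran-3(6H)-one | CC1=CC(=O)C(OC1O)[C@](O)(C(C)C)CCC(C)=C | intermediate
14 | (2RS,6RS)-6-[(3R)-3-hydroxy-2,6-dimethylhept-6-en-3-yl]-3-methyl-5-oxo-5,6-dihydro-2H-pyran-2-yl acetate, formed in the flask | CC1=CC(=O)C(OC1OC(C)=O)[C@](O)(C(C)C)CCC(C)=C | intermediate
15 | 2-[(3R)-3-hydroxy-2,6-dimethylhept-6-en-3-yl]-5-methylpyrylium-3-olate, formed in the flask | [O-]c1cc(C)c[o+]c1[C@](O)(C(C)C)CCC(C)=C | intermediate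
16 | (3R,3aS,7S,8aR)-3-hydroxy-6,8a-dimethyl-3-(propan-2-yl)-1,2,3,7,8,8a-hexahydro-4H-3a,7-epoxyazulen-4-one (oxygen bridge α, C8a methyl and C3 hydroxyl β) | C1=C(C)[C@@H]3C[C@@]2(C)CC[C@@](O)(C(C)C)[C@]2(O3)C1=O | intermediate
17 | bis(diiodosamarium) enolate alkoxide of 18 (trivalent samarium on the C4 enolate oxygen and on the C7 oxygen), formed in the flask | C1=C(C)[C@@H](O[Sm](I)I)C[C@@]2(C)CC[C@@](O)(C(C)C)C2=C1O[Sm](I)I | intermediate
18 | (3R,3aR,7S,8aR)-3,7-dihydroxy-6,8a-dimethyl-3-(propan-2-yl)-2,3,3a,7,8,8a-hexahydroazulen-4(1H)-one (3a-H α, trans-fused) | C1=C(C)[C@@H](O)C[C@@]2(C)CC[C@@](O)(C(C)C)[C@@H]2C1=O | intermediate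
19 | (3R,3aR,7S,8aR)-3-hydroxy-6,8a-dimethyl-4-oxo-3-(propan-2-yl)-1,2,3,3a,4,7,8,8a-octahydroazulen-7-yl acetate | C1=C(C)[C@@H](OC(C)=O)C[C@@]2(C)CC[C@@](O)(C(C)C)[C@@H]2C1=O | intermediate
20 | diiodosamarium 4,6-dienolate of 21 (trivalent samarium on the C4 oxygen, double bonds C4=C5 and C6=C7), formed in the flask | C1(O[Sm](I)I)=CC(C)=CC[C@@]2(C)CC[C@@](O)(C(C)C)[C@H]12 | intermediate
21 | (3R,3aR,8aR)-3-hydroxy-6,8a-dimethyl-3-(propan-2-yl)-2,3,3a,5,8,8a-hexahydroazulen-4(1H)-one | C1C(C)=CC[C@@]2(C)CC[C@@](O)(C(C)C)[C@@H]2C1=O | intermediate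
22 | jaeschkeanadiol, (3R,3aS,4S,8aR)-6,8a-dimethyl-3-(propan-2-yl)-1,2,3,3a,4,5,8,8a-octahydroazulene-3,4-diol | CC1=CC[C@@]2(C)CC[C@@](O)(C(C)C)[C@@H]2[C@@H](O)C1 | intermediate
23 | 4-(acetyloxy)benzoyl chloride | CC(=O)Oc1ccc(cc1)C(Cl)=O | starting material
24 | (3R,3aS,4S,8aR)-3-hydroxy-6,8a-dimethyl-3-(propan-2-yl)-1,2,3,3a,4,5,8,8a-octahydroazulen-4-yl 4-(acetyloxy)benzoate | CC1=CC[C@@]2(C)CC[C@@](O)(C(C)C)[C@@H]2[C@@H](OC(=O)c2ccc(OC(C)=O)cc2)C1 | intermediate
25 | ferutinine, (3R,3aS,4S,8aR)-3-hydroxy-6,8a-dimethyl-3-(propan-2-yl)-1,2,3,3a,4,5,8,8a-octahydroazulen-4-yl 4-hydroxybenzoate | CC1=CC[C@@]2(C)CC[C@@](O)(C(C)C)[C@@H]2[C@@H](OC(=O)c2ccc(O)cc2)C1 | target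

**Step count**

Total steps: 14. Longest linear sequence: 13 (steps 1–4 and 6–14; step 5 is a one-step branch).

**Steps most likely to fail**

Step 8. The ylide may dimerise, or the β-hydroxy ketone 14 may lose its side chain by retro-aldol cleavage, before the hindered 1,1-disubstituted alkene adds; the facial bias also rests on a conformational preference of the free carbinol. The fallback masks the hydroxyl, which closes the retro-aldol channel and puts a silyloxy group in the in-plane position. It sets out from 13: acetylation (Ac2O, pyridine, 0 °C) with isolation of 14, then silylation of the tertiary hydroxyl with N-(trimethylsilyl)imidazole to give the trimethylsilyl ether of the acetate F1. Et3N in MeCN at 70 °C would then lead through the silylated oxidopyrylium F2 to the silylated cycloadduct F3. Citric acid in methanol cleaves the silyl ether, and the fallback comes back to the route at 16.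

Step 9. Poor facial selectivity in the protonation of enolate 17 at C3a would give the cis-fused epimer alongside 18. The fallback replaces kinetic protonation by thermodynamic control on a protected substrate. It sets out from 16: the reduction is run as in step 9, and the mixture of 18 and its cis-fused C3a epimer F4 is silylated on both hydroxyls with N-(trimethylsilyl)imidazole. This gives the cis-fused bis(trimethylsilyl) ether F5 and the trans-fused bis(trimethylsilyl) ether F6. DBU in toluene should equilibrate F5 into F6 through the cross-conjugated dienolate, the silyl ether on C3 blocking retro-aldol cleavage. Citric acid in methanol removes both silyl groups, and the fallback comes back to the route at 18.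

Step 11. Protonation of dienolate 20 at the γ-carbon C7 would return a conjugated enone, and excess reductant could reduce the ketone. The fallback delivers the hydrogen to C5 by a sigmatropic process instead of a protonation. It sets out from 18: a Mitsunobu reaction at the C7 hydroxyl with N-isopropylidene-N'-(2-nitrobenzenesulfonyl)hydrazine (PPh3, diethyl azodicarboxylate, THF, 0 °C, inversion at C7) would give the sulfonyl hydrazone adduct F7. Hydrolysis in trifluoroethanol–water releases the allylic diazene F8, which loses dinitrogen by a retro-ene shift that places hydrogen on C5 and the double bond at C6=C7. The fallback comes back to the route at 21, so steps 10 and 11 are then not needed.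

**Further compounds**

F1 | step 8 | (2RS,6RS)-3-methyl-6-[(3R)-2,6-dimethyl-3-(trimethylsilyloxy)hept-6-en-3-yl]-5-oxo-5,6-dihydro-2H-pyran-2-yl acetate | CC1=CC(=O)C(OC1OC(C)=O)[C@](O[Si](C)(C)C)(C(C)C)CCC(C)=C
F2 | step 8 | 2-[(3R)-2,6-dimethyl-3-(trimethylsilyloxy)hept-6-en-3-yl]-5-methylpyrylium-3-olate | [O-]c1cc(C)c[o+]c1[C@](O[Si](C)(C)C)(C(C)C)CCC(C)=C
F3 | step 8 | (3R,3aS,7S,8aR)-6,8a-dimethyl-3-(propan-2-yl)-3-(trimethylsilyloxy)-1,2,3,7,8,8a-hexahydro-4H-3a,7-epoxyazulen-4-one | C1=C(C)[C@@H]3C[C@@]2(C)CC[C@@](O[Si](C)(C)C)(C(C)C)[C@]2(O3)C1=O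
F4 | step 9 | C3a epimer of 18 (3a-H β, cis-fused), (3R,3aS,7S,8aR)-3,7-dihydroxy-6,8a-dimethyl-3-(propan-2-yl)-2,3,3a,7,8,8a-hexahydroazulen-4(1H)-one | C1=C(C)[C@@H](O)C[C@@]2(C)CC[C@@](O)(C(C)C)[C@H]2C1=O
F5 | step 9 | 3,7-bis(trimethylsilyl) ether of F4 (cis-fused) | C1=C(C)[C@@H](O[Si](C)(C)C)C[C@@]2(C)CC[C@@](O[Si](C)(C)C)(C(C)C)[C@H]2C1=O
F6 | step 9 | 3,7-bis(trimethylsilyl) ether of 18 (trans-fused) | C1=C(C)[C@@H](O[Si](C)(C)C)C[C@@]2(C)CC[C@@](O[Si](C)(C)C)(C(C)C)[C@@H]2C1=O
F7 | step 11 | N-[(3R,3aR,7R,8aR)-3-hydroxy-6,8a-dimethyl-4-oxo-3-(propan-2-yl)-1,2,3,3a,4,7,8,8a-octahydroazulen-7-yl]-2-nitro-N'-(propan-2-ylidene)benzenesulfonohydrazide (C7–N β) | C1=C(C)[C@H](N(N=C(C)C)S(=O)(=O)c3ccccc3[N+](=O)[O-])C[C@@]2(C)CC[C@@](O)(C(C)C)[C@@H]2C1=O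
F8 | step 11 | (3R,3aR,7R,8aR)-7-diazenyl-3-hydroxy-6,8a-dimethyl-3-(propan-2-yl)-2,3,3a,7,8,8a-hexahydroazulen-4(1H)-one | C1=C(C)[C@H](N=N)C[C@@]2(C)CC[C@@](O)(C(C)C)[C@@H]2C1=O
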